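**Plan**

- Locants: C1 is the ring carbon carrying OH and C7H2OBz, C2 the CHOH next to C3H2–C4H2, C5 the CHOBz carbon, C6 the CHOH between C5 and C1.
- Retrosynthesis: the O1/O6 acetal and the C2 carbinol go back to a C2 ketone, then the ring bond C4–C5 is cut. C5 carries oxygen and sits three bonds from the C2 carbonyl, so it can be an α-benzoyloxy radical freed from a carboxyl on C5 that adds to C4 of a C2 vinyl ketone. The chain is cut further at C1–C2 (acryloyl anion plus C1 ketone) and C1–C7 (one-carbon homologation of a tartrate ester).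
- Forward: diethyl D-tartrate supplies C1, C6, C5 and the carboxyl carbon; C7 and then C2–C4 are joined to it; the only carbocycle (C1–C6) closes in step 12 by 6-endo radical addition.
- Stereochemistry: C6 comes from D-tartrate; C1 from chelation-controlled addition next to C6; C5 from the ring closure, held trans to O6 by a trans-dioxolane over O1/O6 that also keeps O1 from lactonising onto the activated carboxyl; C2 from axial hydride attack on the locked chair.

Key step: step 12

Remark: the 4-methoxybenzylidene acetal carbon made in step 8 forms without control, so compounds 15 to 23 are carried as both epimers at that carbon (left open in the SMILES); the centre is removed in step 14.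

**Route**

Step 1
Reactants: 1 diethyl D-tartrate
Product: 3 diethyl (2S,3S)-2-hydroxy-3-[(4-methoxybenzyl)oxy]butanedioate, via stannylene acetal 2 (not isolated)
Conditions: Bu2SnO, toluene, reflux (Dean–Stark); then PMBCl, CsF, DMF, rt
Reagents that add atoms: 4-methoxybenzyl chloride, COc1ccc(CCl)cc1
Why: Stannylene acetal activation followed by Williamson-type O-alkylation lets exactly one of the two homotopic hydroxyls of the C2-symmetric diol react, giving the mono-PMB ether (the future chelating O6 group) without touching either stereocentre.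

Step 2
Reactants: 3 diethyl (2S,3S)-2-hydroxy-3-[(4-methoxybenzyl)oxy]butanedioate
Product: 4 ethyl (2S,3R)-3,4-dihydroxy-2-[(4-methoxybenzyl)oxy]butanoate
Conditions: BH3·SMe2, NaBH4 (5 mol %), THF, 0 °C to rt; MeOH quench
Reagents that add atoms: none
Why: Hydroxyl-directed borane reduction of an α-hydroxy ester: the free C5 hydroxyl becomes an alkoxyborane that delivers hydride only to its own neighbouring ester, so the ester next to the PMB ether survives and the two tartrate termini are told apart.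

Step 3
Reactants: 4 ethyl (2S,3R)-3,4-dihydroxy-2-[(4-methoxybenzyl)oxy]butanoate
Product: 6 ethyl (2S,3R)-4-[(tert-butyldiphenylsilyl)oxy]-2-[(4-methoxybenzyl)oxy]-3-[(triethylsilyl)oxy]butanoate, via mono-TBDPS ether 5 (not isolated)
Conditions: TBDPSCl, imidazole, CH2Cl2, 0 °C; then TESCl, rt
Reagents that add atoms: tert-butyl(chloro)diphenylsilane, CC(C)(C)[Si](Cl)(c1ccccc1)c1ccccc1; chlorotriethylsilane, CC[Si](Cl)(CC)CC
Why: Sterically graded silyl ether formation: bulky TBDPSCl takes only the primary hydroxyl and TESCl then caps the secondary one in the same flask, giving an acid-robust group on the future carboxyl carbon and an acid-labile one on O5.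

Step 4
Reactants: 6 ethyl (2S,3R)-4-[(tert-butyldiphenylsilyl)oxy]-2-[(4-methoxybenzyl)oxy]-3-[(triethylsilyl)oxy]butanoate
Product: 7 (3S,4R)-5-[(tert-butyldiphenylsilyl)oxy]-1-chloro-3-[(4-methoxybenzyl)oxy]-4-[(triethylsilyl)oxy]pentan-2-one
Conditions: ICH2Cl, MeLi·LiBr, THF, −78 °C; AcOH quench at −78 °C
Reagents that add atoms: chloroiodomethane, ClCI
Why: Halomethyllithium homologation of an ester (acyl substitution by chloromethyllithium made by iodine–lithium exchange): the α-alkoxy-chelated tetrahedral lithium alkoxide persists at −78 °C and collapses to the chloromethyl ketone only on protonation, which prevents a second addition and leaves C6 untouched.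

Step 5
Reactants: 7 (3S,4R)-5-[(tert-butyldiphenylsilyl)oxy]-1-chloro-3-[(4-methoxybenzyl)oxy]-4-[(triethylsilyl)oxy]pentan-2-one; 8 sodium benzoate
Product: 9 (3S,4R)-5-[(tert-butyldiphenylsilyl)oxy]-3-[(4-methoxybenzyl)oxy]-2-oxo-4-[(triethylsilyl)oxy]pentyl benzoate
Conditions: NaI (cat.), DMF, rt
Reagents that add atoms: none
Why: SN2 displacement at an α-halo ketone by carboxylate, with Finkelstein assistance from iodide, installs the C7 benzoate under nearly neutral conditions.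

Step 6
Reactants: 9 (3S,4R)-5-[(tert-butyldiphenylsilyl)oxy]-3-[(4-methoxybenzyl)oxy]-2-oxo-4-[(triethylsilyl)oxy]pentyl benzoate; 10 methoxyallene
Product: 13 (2R)-2-{(1S,2R)-3-[(tert-butyldiphenylsilyl)oxy]-2-hydroxy-1-[(4-methoxybenzyl)oxy]propyl}-2-hydroxy-3-oxopent-4-en-1-yl benzoate, via 1-lithio-1-methoxyallene 11 (not isolated), via allenyl carbinol 12 (not isolated)
Conditions: 10, nBuLi, Et2O, −40 °C; added to 9 precomplexed with MgBr2·OEt2, CH2Cl2, −78 °C; then 1 M H2SO4, THF, 0 °C to rt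
Reagents that add atoms: water, O
Why: Cram-chelate-controlled 1,2-addition followed by enol ether hydrolysis: magnesium bridges the ketone oxygen and the α-OPMB oxygen (the benzoate and silyl ether oxygens are poor ligands), 1-lithio-1-methoxyallene, which reacts at its α-carbon as an acryloyl anion equivalent, enters from the face of the C6 hydrogen and sets C1 as R, and the acidic work-up turns the methoxyallene into the vinyl ketone while removing the TES ether.

Step 7
Reactants: 13 (2R)-2-{(1S,2R)-3-[(tert-butyldiphenylsilyl)oxy]-2-hydroxy-1-[(4-methoxybenzyl)oxy]propyl}-2-hydroxy-3-oxopent-4-en-1-yl benzoate; 14 benzoyl chloride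
Product: 15 (2R)-2-{(1S,2R)-2-(benzoyloxy)-3-[(tert-butyldiphenylsilyl)oxy]-1-[(4-methoxybenzyl)oxy]propyl}-2-hydroxy-3-oxopent-4-en-1-yl benzoate
Conditions: pyridine, CH2Cl2, 0 °C
Reagents that add atoms: none
Why: Pyridine-mediated O-acylation (Einhorn conditions) of the only secondary hydroxyl; the tertiary α-ketol hydroxyl does not react and no nucleophilic catalyst is used that could add to the vinyl ketone.

Step 8
Reactants: 15 (2R)-2-{(1S,2R)-2-(benzoyloxy)-3-[(tert-butyldiphenylsilyl)oxy]-1-[(4-methoxybenzyl)oxy]propyl}-2-hydroxy-3-oxopent-4-en-1-yl benzoate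
Product: 16 {(4R,5S)-5-[(1R)-1-(benzoyloxy)-2-[(tert-butyldiphenylsilyl)oxy]ethyl]-2-(4-methoxyphenyl)-4-(prop-2-enoyl)-1,3-dioxolan-4-yl}methyl benzoate (both acetal epimers)
Conditions: DDQ, 4 Å molecular sieves, CH2Cl2, 0 °C to rt
Reagents that add atoms: none
Why: DDQ oxidative acetalisation of a PMB ether: hydride abstraction gives a benzylic oxocarbenium ion that the neighbouring tertiary C1 hydroxyl traps under anhydrous conditions, which masks that hydroxyl (free, it would lactonise onto the activated C5 carboxyl) and ties O1 and O6 into a trans-dioxolane.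

Step 9
Reactants: 16 {(4R,5S)-5-[(1R)-1-(benzoyloxy)-2-[(tert-butyldiphenylsilyl)oxy]ethyl]-2-(4-methoxyphenyl)-4-(prop-2-enoyl)-1,3-dioxolan-4-yl}methyl benzoate
Product: 17 {(4R,5S)-5-[(1R)-1-(benzoyloxy)-2-hydroxyethyl]-2-(4-methoxyphenyl)-4-(prop-2-enoyl)-1,3-dioxolan-4-yl}methyl benzoate (both acetal epimers)
Conditions: HF·pyridine, pyridine, THF, 0 °C to rt
Reagents that add atoms: none
Why: Fluoride-mediated desilylation; the pyridine-buffered, weakly acidic medium removes the primary TBDPS ether while leaving the acetal intact and disfavouring migration of the neighbouring benzoate.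

Step 10
Reactants: 17 {(4R,5S)-5-[(1R)-1-(benzoyloxy)-2-hydroxyethyl]-2-(4-methoxyphenyl)-4-(prop-2-enoyl)-1,3-dioxolan-4-yl}methyl benzoate
Product: 19 (2S)-2-(benzoyloxy)-2-[(4S,5R)-5-[(benzoyloxy)methyl]-2-(4-methoxyphenyl)-5-(prop-2-enoyl)-1,3-dioxolan-4-yl]acetic acid (both acetal epimers), via aldehyde 18 (not isolated)
Conditions: TEMPO (cat.), PhI(OAc)2, MeCN/H2O (1:1), rt
Reagents that add atoms: water, O
Why: Nitroxyl-catalysed oxidation with PhI(OAc)2 as terminal oxidant takes the primary alcohol through the aldehyde hydrate to the acid in aqueous acetonitrile without touching the enone, the acetal or the benzoates.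

Step 11
Reactants: 19 (2S)-2-(benzoyloxy)-2-[(4S,5R)-5-[(benzoyloxy)methyl]-2-(4-methoxyphenyl)-5-(prop-2-enoyl)-1,3-dioxolan-4-yl]acetic acid; 20 N-hydroxyphthalimide
Product: 21 1,3-dioxo-1,3-dihydro-2H-isoindol-2-yl (2S)-2-(benzoyloxy)-2-[(4S,5R)-5-[(benzoyloxy)methyl]-2-(4-methoxyphenyl)-5-(prop-2-enoyl)-1,3-dioxolan-4-yl]acetate (both acetal epimers)
Conditions: DIC, CH2Cl2, 0 °C to rt
Reagents that add atoms: none
Why: Carbodiimide (Steglich-type) esterification of the acid with N-hydroxyphthalimide gives the redox-active ester; base and acyl-transfer catalyst are left out so that nothing adds to the vinyl ketone.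

Step 12
Reactants: 21 1,3-dioxo-1,3-dihydro-2H-isoindol-2-yl (2S)-2-(benzoyloxy)-2-[(4S,5R)-5-[(benzoyloxy)methyl]-2-(4-methoxyphenyl)-5-(prop-2-enoyl)-1,3-dioxolan-4-yl]acetate
Product: 22 [(3aR,7R,7aS)-7-(benzoyloxy)-2-(4-methoxyphenyl)-4-oxohexahydro-2H-1,3-benzodioxol-3a-yl]methyl benzoate (both acetal epimers)
Conditions: undivided cell, reticulated vitreous carbon cathode, zinc anode, nBu4NBF4 (0.1 M), HFIP (5 equiv), DMF (5 mM in 21), constant current, 2.2 F/mol, rt
Reagents that add atoms: none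
Why: One-electron reduction of the N-acyloxyphthalimide at the cathode (it is reduced well before the vinyl ketone) gives a radical anion that fragments into phthalimide anion, CO2 and the C5 α-benzoyloxy radical; this nucleophilic radical adds to C4, the β-carbon of the C2 enone, and the α-keto radical at C3 is then reduced and protonated by HFIP. It is the intramolecular form of the electroreductive decarboxylative Giese addition of redox-active esters. The six-membered carbocycle closes in the 6-endo-trig mode, because attack at the enone terminus is polarity-matched and gives the stabilised α-keto radical, whereas 5-exo attack at C3 would give a primary radical on a trans-fused bicyclo[3.3.0] skeleton. The new C5 stereocentre is controlled by the trans-dioxolane over O1 and O6: the chair-like transition state must hold both acetal oxygens equatorial and C7 axial, so the benzoyloxy group on the planar radical takes the pseudo-equatorial site, trans to O6 and away from the axial C7H2OBz. The step needs selective reduction of the ester, ring closure faster than hydrogen capture or oligomerisation, and trans selectivity at C5; the potential gap, high dilution with controlled charge, and the acetal lock are expected to secure these, and the earlier C5 configuration is irrelevant because the radical is planar.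

Step 13
Reactants: 22 [(3aR,7R,7aS)-7-(benzoyloxy)-2-(4-methoxyphenyl)-4-oxohexahydro-2H-1,3-benzodioxol-3a-yl]methyl benzoate
Product: 23 [(3aS,4R,7R,7aS)-7-(benzoyloxy)-4-hydroxy-2-(4-methoxyphenyl)hexahydro-2H-1,3-benzodioxol-3a-yl]methyl benzoate (both acetal epimers)
Conditions: NaBH4, MeOH/CH2Cl2, −40 °C
Reagents that add atoms: none
Why: Borohydride reduction of a conformationally locked cyclohexanone: the trans-fused acetal fixes the chair with C7H2OBz axial on C1, so hydride attacks C2 axially from the opposite face and the new hydroxyl becomes equatorial, trans to O1 and cis to C7 (4R in the product numbering).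

Step 14
Reactants: 23 [(3aS,4R,7R,7aS)-7-(benzoyloxy)-4-hydroxy-2-(4-methoxyphenyl)hexahydro-2H-1,3-benzodioxol-3a-yl]methyl benzoate
Product: 24 [(1S,2S,3R,6R)-3-(benzoyloxy)-1,2,6-trihydroxycyclohexyl]methyl benzoate
Conditions: AcOH/H2O (4:1), 40 °C
Reagents that add atoms: none
Why: Acid-catalysed acetal hydrolysis; the strained trans-fused 4-methoxybenzylidene acetal should be cleaved by aqueous acetic acid under conditions that leave both benzoates in place and unmoved.

**Compound list**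

1 | diethyl D-tartrate | CCOC(=O)[C@@H](O)[C@H](O)C(=O)OCC | starting material
2 | diethyl (4S,5S)-2,2-dibutyl-1,3,2-dioxastannolane-4,5-dicarboxylate | CCOC(=O)[C@H]1O[Sn](CCCC)(CCCC)O[C@@H]1C(=O)OCC | intermediate
3 | diethyl (2S,3S)-2-hydroxy-3-[(4-methoxybenzyl)oxy]butanedioate | CCOC(=O)[C@@H](OCc1ccc(OC)cc1)[C@H](O)C(=O)OCC | intermediate
4 | ethyl (2S,3R)-3,4-dihydroxy-2-[(4-methoxybenzyl)oxy]butanoate | CCOC(=O)[C@@H](OCc1ccc(OC)cc1)[C@H](O)CO | intermediate
5 | ethyl (2S,3R)-4-[(tert-butyldiphenylsilyl)oxy]-3-hydroxy-2-[(4-methoxybenzyl)oxy]butanoate | CCOC(=O)[C@@H](OCc1ccc(OC)cc1)[C@H](O)CO[Si](c1ccccc1)(c1ccccc1)C(C)(C)C | intermediate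
6 | ethyl (2S,3R)-4-[(tert-butyldiphenylsilyl)oxy]-2-[(4-methoxybenzyl)oxy]-3-[(triethylsilyl)oxy]butanoate | CCOC(=O)[C@@H](OCc1ccc(OC)cc1)[C@H](O[Si](CC)(CC)CC)CO[Si](c1ccccc1)(c1ccccc1)C(C)(C)C | intermediate
7 | (3S,4R)-5-[(tert-butyldiphenylsilyl)oxy]-1-chloro-3-[(4-methoxybenzyl)oxy]-4-[(triethylsilyl)oxy]pentan-2-one | ClCC(=O)[C@@H](OCc1ccc(OC)cc1)[C@H](O[Si](CC)(CC)CC)CO[Si](c1ccccc1)(c1ccccc1)C(C)(C)C | intermediate
8 | sodium benzoate | [Na+].[O-]C(=O)c1ccccc1 | starting material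
9 | (3S,4R)-5-[(tert-butyldiphenylsilyl)oxy]-3-[(4-methoxybenzyl)oxy]-2-oxo-4-[(triethylsilyl)oxy]pentyl benzoate | O=C(OCC(=O)[C@@H](OCc1ccc(OC)cc1)[C@H](O[Si](CC)(CC)CC)CO[Si](c1ccccc1)(c1ccccc1)C(C)(C)C)c1ccccc1 | intermediate
10 | methoxyallene (1-methoxypropa-1,2-diene) | COC=C=C | starting material
11 | 1-lithio-1-methoxyallene | [Li]C(OC)=C=C | intermediate
12 | (2R)-2-{(1S,2R)-3-[(tert-butyldiphenylsilyl)oxy]-1-[(4-methoxybenzyl)oxy]-2-[(triethylsilyl)oxy]propyl}-2-hydroxy-3-methoxypenta-3,4-dien-1-yl benzoate | C=C=C(OC)[C@@](O)(COC(=O)c1ccccc1)[C@@H](OCc1ccc(OC)cc1)[C@H](O[Si](CC)(CC)CC)CO[Si](c1ccccc1)(c1ccccc1)C(C)(C)C | intermediate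
13 | (2R)-2-{(1S,2R)-3-[(tert-butyldiphenylsilyl)oxy]-2-hydroxy-1-[(4-methoxybenzyl)oxy]propyl}-2-hydroxy-3-oxopent-4-en-1-yl benzoate | C=CC(=O)[C@@](O)(COC(=O)c1ccccc1)[C@@H](OCc1ccc(OC)cc1)[C@H](O)CO[Si](c1ccccc1)(c1ccccc1)C(C)(C)C | intermediate
14 | benzoyl chloride | O=C(Cl)c1ccccc1 | starting material
15 | (2R)-2-{(1S,2R)-2-(benzoyloxy)-3-[(tert-butyldiphenylsilyl)oxy]-1-[(4-methoxybenzyl)oxy]propyl}-2-hydroxy-3-oxopent-4-en-1-yl benzoate | C=CC(=O)[C@@](O)(COC(=O)c1ccccc1)[C@@H](OCc1ccc(OC)cc1)[C@H](OC(=O)c1ccccc1)CO[Si](c1ccccc1)(c1ccccc1)C(C)(C)C | intermediate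
16 | {(4R,5S)-5-[(1R)-1-(benzoyloxy)-2-[(tert-butyldiphenylsilyl)oxy]ethyl]-2-(4-methoxyphenyl)-4-(prop-2-enoyl)-1,3-dioxolan-4-yl}methyl benzoate, both epimers at the acetal carbon | C=CC(=O)[C@]1(COC(=O)c2ccccc2)OC(c2ccc(OC)cc2)O[C@H]1[C@H](OC(=O)c1ccccc1)CO[Si](c1ccccc1)(c1ccccc1)C(C)(C)C | intermediate
17 | {(4R,5S)-5-[(1R)-1-(benzoyloxy)-2-hydroxyethyl]-2-(4-methoxyphenyl)-4-(prop-2-enoyl)-1,3-dioxolan-4-yl}methyl benzoate, both epimers at the acetal carbon | C=CC(=O)[C@]1(COC(=O)c2ccccc2)OC(c2ccc(OC)cc2)O[C@H]1[C@H](OC(=O)c1ccccc1)CO | intermediate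
18 | {(4R,5S)-5-[(1S)-1-(benzoyloxy)-2-oxoethyl]-2-(4-methoxyphenyl)-4-(prop-2-enoyl)-1,3-dioxolan-4-yl}methyl benzoate, both epimers at the acetal carbon | C=CC(=O)[C@]1(COC(=O)c2ccccc2)OC(c2ccc(OC)cc2)O[C@H]1[C@H](OC(=O)c1ccccc1)C=O | intermediate
19 | (2S)-2-(benzoyloxy)-2-[(4S,5R)-5-[(benzoyloxy)methyl]-2-(4-methoxyphenyl)-5-(prop-2-enoyl)-1,3-dioxolan-4-yl]acetic acid, both epimers at the acetal carbon | C=CC(=O)[C@]1(COC(=O)c2ccccc2)OC(c2ccc(OC)cc2)O[C@H]1[C@H](OC(=O)c1ccccc1)C(=O)O | intermediate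
20 | N-hydroxyphthalimide | ON1C(=O)c2ccccc2C1=O | starting material
21 | 1,3-dioxo-1,3-dihydro-2H-isoindol-2-yl (2S)-2-(benzoyloxy)-2-[(4S,5R)-5-[(benzoyloxy)methyl]-2-(4-methoxyphenyl)-5-(prop-2-enoyl)-1,3-dioxolan-4-yl]acetate, both epimers at the acetal carbon | C=CC(=O)[C@]1(COC(=O)c2ccccc2)OC(c2ccc(OC)cc2)O[C@H]1[C@H](OC(=O)c1ccccc1)C(=O)ON1C(=O)c2ccccc2C1=O | intermediate
22 | [(3aR,7R,7aS)-7-(benzoyloxy)-2-(4-methoxyphenyl)-4-oxohexahydro-2H-1,3-benzodioxol-3a-yl]methyl benzoate, both epimers at the acetal carbon | O=C(OC[C@@]12OC(c3ccc(OC)cc3)O[C@H]1[C@H](OC(=O)c1ccccc1)CCC2=O)c1ccccc1 | intermediate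
23 | [(3aS,4R,7R,7aS)-7-(benzoyloxy)-4-hydroxy-2-(4-methoxyphenyl)hexahydro-2H-1,3-benzodioxol-3a-yl]methyl benzoate, both epimers at the acetal carbon | O=C(OC[C@@]12OC(c3ccc(OC)cc3)O[C@H]1[C@H](OC(=O)c1ccccc1)CC[C@H]2O)c1ccccc1 | intermediate
24 | [(1S,2S,3R,6R)-3-(benzoyloxy)-1,2,6-trihydroxycyclohexyl]methyl benzoate | O=C(OC[C@]1(O)[C@H](O)CC[C@@H](OC(=O)c2ccccc2)[C@@H]1O)c1ccccc1 | target

**Totals**

Total step count: 14. Longest linear sequence: 14 steps (1 to 24).

**Steps most likely to fail**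

Step 12. The C5 radical may be reduced or pick up a hydrogen atom before it closes the ring, or add to a second molecule, and the acetal-locked chair may still let some C5 epimer through. The fallback sets out from acid 19 and comes back at ketone 22, using a reductant-free radical chain (Barton decarboxylation with group transfer). Acid 19 is coupled with 1-hydroxypyridine-2(1H)-thione (DCC, CH2Cl2, dark) to give the thiohydroxamate ester 2-thioxopyridin-1(2H)-yl (2S)-2-(benzoyloxy)-2-[(4S,5R)-5-[(benzoyloxy)methyl]-2-(4-methoxyphenyl)-5-(prop-2-enoyl)-1,3-dioxolan-4-yl]acetate F1. Visible-light irradiation at high dilution without any hydrogen donor should let the C5 radical cyclise and the α-keto radical take the pyridylthio group from a second ester, giving [(3aR,7R,7aS)-7-(benzoyloxy)-2-(4-methoxyphenyl)-4-oxo-5-(pyridin-2-ylsulfanyl)hexahydro-2H-1,3-benzodioxol-3a-yl]methyl benzoate F2. Bu3SnH/AIBN in toluene at 80 °C then removes the sulfanyl group to return 22.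

Step 6. The nucleophile may attack the non-chelated ketone (poor facial selectivity at C1), deprotonate the acidic C7 methylene, or exchange metal with MgBr2 and react through its γ-carbon. The fallback sets out from ketone 9 and comes back at 13, building the acryloyl group stepwise with a true Grignard reagent. Vinylmagnesium bromide (THF, −78 °C) adds under chelate control to give (2R)-2-{(1S,2R)-3-[(tert-butyldiphenylsilyl)oxy]-1-[(4-methoxybenzyl)oxy]-2-[(triethylsilyl)oxy]propyl}-2-hydroxybut-3-en-1-yl benzoate F3. Lemieux–Johnson cleavage (OsO4 cat., NaIO4, 2,6-lutidine, dioxane/H2O) gives (2R)-2-{(1S,2R)-3-[(tert-butyldiphenylsilyl)oxy]-1-[(4-methoxybenzyl)oxy]-2-[(triethylsilyl)oxy]propyl}-2-hydroxy-3-oxopropyl benzoate F4. A second addition of vinylmagnesium bromide gives (2S)-2-{(1S,2R)-3-[(tert-butyldiphenylsilyl)oxy]-1-[(4-methoxybenzyl)oxy]-2-[(triethylsilyl)oxy]propyl}-2,3-dihydroxypent-4-en-1-yl benzoate F5 as both carbinol epimers. Dess–Martin oxidation of the secondary allylic alcohol gives (2R)-2-{(1S,2R)-3-[(tert-butyldiphenylsilyl)oxy]-1-[(4-methoxybenzyl)oxy]-2-[(triethylsilyl)oxy]propyl}-2-hydroxy-3-oxopent-4-en-1-yl benzoate F6, and 1 M H2SO4 in THF removes the TES ether to give 13.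

Step 4. The carbenoid may add a second time once the tetrahedral intermediate collapses, or enolisation may erode C6. The fallback sets out from ester 6 and comes back at ketone 9, avoiding the carbenoid altogether. iBu2AlH (CH2Cl2, −78 °C) gives (2S,3R)-4-[(tert-butyldiphenylsilyl)oxy]-2-[(4-methoxybenzyl)oxy]-3-[(triethylsilyl)oxy]butanal F7. Wittig methylenation (Ph3P=CH2, THF, −78 to 0 °C) gives tert-butyl{[(2R,3R)-3-[(4-methoxybenzyl)oxy]-2-[(triethylsilyl)oxy]pent-4-en-1-yl]oxy}diphenylsilane F8. Upjohn dihydroxylation (OsO4 cat., NMO, acetone/H2O) gives (3R,4R)-5-[(tert-butyldiphenylsilyl)oxy]-3-[(4-methoxybenzyl)oxy]-4-[(triethylsilyl)oxy]pentane-1,2-diol F9 as both carbinol epimers. Selective acylation of the primary hydroxyl with 14 (2,4,6-collidine, CH2Cl2, −78 °C) gives (3R,4R)-5-[(tert-butyldiphenylsilyl)oxy]-2-hydroxy-3-[(4-methoxybenzyl)oxy]-4-[(triethylsilyl)oxy]pentyl benzoate F10, and Dess–Martin oxidation gives 9.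

**Further compounds**

F1 | step 12 | 2-thioxopyridin-1(2H)-yl (2S)-2-(benzoyloxy)-2-[(4S,5R)-5-[(benzoyloxy)methyl]-2-(4-methoxyphenyl)-5-(prop-2-enoyl)-1,3-dioxolan-4-yl]acetate, both epimers at the acetal carbon | C=CC(=O)[C@]1(COC(=O)c2ccccc2)OC(c2ccc(OC)cc2)O[C@H]1[C@H](OC(=O)c1ccccc1)C(=O)ON1C=CC=CC1=S
F2 | step 12 | [(3aR,7R,7aS)-7-(benzoyloxy)-2-(4-methoxyphenyl)-4-oxo-5-(pyridin-2-ylsulfanyl)hexahydro-2H-1,3-benzodioxol-3a-yl]methyl benzoate, epimers at C5 and at the acetal carbon | O=C(OC[C@@]12OC(c3ccc(OC)cc3)O[C@H]1[C@H](OC(=O)c1ccccc1)CC(Sc1ccccn1)C2=O)c1ccccc1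
F3 | step 6 | (2R)-2-{(1S,2R)-3-[(tert-butyldiphenylsilyl)oxy]-1-[(4-methoxybenzyl)oxy]-2-[(triethylsilyl)oxy]propyl}-2-hydroxybut-3-en-1-yl benzoate | C=C[C@@](O)(COC(=O)c1ccccc1)[C@@H](OCc1ccc(OC)cc1)[C@H](O[Si](CC)(CC)CC)CO[Si](c1ccccc1)(c1ccccc1)C(C)(C)C
F4 | step 6 | (2R)-2-{(1S,2R)-3-[(tert-butyldiphenylsilyl)oxy]-1-[(4-methoxybenzyl)oxy]-2-[(triethylsilyl)oxy]propyl}-2-hydroxy-3-oxopropyl benzoate | O=C[C@@](O)(COC(=O)c1ccccc1)[C@@H](OCc1ccc(OC)cc1)[C@H](O[Si](CC)(CC)CC)CO[Si](c1ccccc1)(c1ccccc1)C(C)(C)C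
F5 | step 6 | (2S)-2-{(1S,2R)-3-[(tert-butyldiphenylsilyl)oxy]-1-[(4-methoxybenzyl)oxy]-2-[(triethylsilyl)oxy]propyl}-2,3-dihydroxypent-4-en-1-yl benzoate, both epimers at C3 | C=CC(O)[C@@](O)(COC(=O)c1ccccc1)[C@@H](OCc1ccc(OC)cc1)[C@H](O[Si](CC)(CC)CC)CO[Si](c1ccccc1)(c1ccccc1)C(C)(C)C
F6 | step 6 | (2R)-2-{(1S,2R)-3-[(tert-butyldiphenylsilyl)oxy]-1-[(4-methoxybenzyl)oxy]-2-[(triethylsilyl)oxy]propyl}-2-hydroxy-3-oxopent-4-en-1-yl benzoate | C=CC(=O)[C@@](O)(COC(=O)c1ccccc1)[C@@H](OCc1ccc(OC)cc1)[C@H](O[Si](CC)(CC)CC)CO[Si](c1ccccc1)(c1ccccc1)C(C)(C)C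
F7 | step 4 | (2S,3R)-4-[(tert-butyldiphenylsilyl)oxy]-2-[(4-methoxybenzyl)oxy]-3-[(triethylsilyl)oxy]butanal | O=C[C@@H](OCc1ccc(OC)cc1)[C@H](O[Si](CC)(CC)CC)CO[Si](c1ccccc1)(c1ccccc1)C(C)(C)C
F8 | step 4 | tert-butyl{[(2R,3R)-3-[(4-methoxybenzyl)oxy]-2-[(triethylsilyl)oxy]pent-4-en-1-yl]oxy}diphenylsilane | C=C[C@@H](OCc1ccc(OC)cc1)[C@H](O[Si](CC)(CC)CC)CO[Si](c1ccccc1)(c1ccccc1)C(C)(C)C
F9 | step 4 | (3R,4R)-5-[(tert-butyldiphenylsilyl)oxy]-3-[(4-methoxybenzyl)oxy]-4-[(triethylsilyl)oxy]pentane-1,2-diol, both epimers at C2 | OCC(O)[C@@H](OCc1ccc(OC)cc1)[C@H](O[Si](CC)(CC)CC)CO[Si](c1ccccc1)(c1ccccc1)C(C)(C)C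
F10 | step 4 | (3R,4R)-5-[(tert-butyldiphenylsilyl)oxy]-2-hydroxy-3-[(4-methoxybenzyl)oxy]-4-[(triethylsilyl)oxy]pentyl benzoate, both epimers at C2 | O=C(OCC(O)[C@@H](OCc1ccc(OC)cc1)[C@H](O[Si](CC)(CC)CC)CO[Si](c1ccccc1)(c1ccccc1)C(C)(C)C)c1ccccc1
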